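**Retrosynthetic overview**
- The target is reached by a final Pd(0) removal of two allyl groups (allyl ester and allyl aryl ether) from a protected (S)-carbinol.
- The only stereocentre comes from a ketoreductase (NADPH-dependent alcohol dehydrogenase) reduction of the aryl isobutyl ketone, done late so nothing can erode it afterwards.
- The diaryl ether comes from an SNAr reaction between a fluoro keto ester (F para to the ketone, ortho to the ester) and a salicylaldehyde-type phenol; the ring-B aldehyde is reduced to CH2OH afterwards.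
- Ring A fragment: 1-bromo-4-fluoro-2-methoxybenzene by ortho-lithiation/CO2, allyl ester formation, then Br/Mg exchange and Weinreb acylation. Ring B fragment: 2-hydroxy-3-methoxy-5-methylbenzaldehyde by demethylation and regioselective 3-O-allylation.
- No ring is constructed: both benzene rings are bought intact, and the order is ring A fragment, ring B fragment, ether union, two reductions, deprotection.

Assumption: an (S)-selective (Prelog-type) engineered ketoreductase that accepts ketone 14 is taken from a commercial KRED screening panel; this route is a proposal and has not been run.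

**Step 1**
Reactants: 1 1-bromo-4-fluoro-2-methoxybenzene
Product: 3 3-bromo-6-fluoro-2-methoxybenzoic acid, via aryllithium 2 (not isolated)
Conditions: LDA (1.1 equiv), THF, −78 °C, 1 h; CO2 (g), −78 °C → rt; 1 M HCl
Reagents that add atoms: carbon dioxide, O=C=O
Why: Directed ortho-metalation with an amide base (no Br/Li exchange) removes the most acidic ring proton, the one flanked by F and OMe, and the aryllithium is carboxylated at −78 °C before LiF loss to an aryne can occur.

**Step 2**
Reactants: 3 3-bromo-6-fluoro-2-methoxybenzoic acid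
Product: 4 allyl 3-bromo-6-fluoro-2-methoxybenzoate
Conditions: allyl bromide (1.2 equiv), K2CO3 (1.5 equiv), DMF, rt, 12 h
Reagents that add atoms: allyl bromide, C=CCBr
Why: SN2 O-alkylation of the carboxylate avoids attack at the di-ortho-substituted carbonyl and installs an ester that can later be removed under neutral Pd(0) conditions.

**Step 3**
Reactants: 5 3-methylbutanoyl chloride
Product: 6 N-methoxy-N,3-dimethylbutanamide
Conditions: MeNH(OMe)·HCl (1.1 equiv), K2CO3 (2.5 equiv), CH2Cl2/H2O, 0 °C → rt
Reagents that add atoms: N,O-dimethylhydroxylamine hydrochloride, CNOC.Cl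
Why: Schotten–Baumann N-acylation of the hydroxylamine by an unhindered acid chloride gives the Weinreb amide cleanly.

**Step 4**
Reactants: 4 allyl 3-bromo-6-fluoro-2-methoxybenzoate; 6 N-methoxy-N,3-dimethylbutanamide
Product: 8 allyl 6-fluoro-2-methoxy-3-(3-methylbutanoyl)benzoate, via arylmagnesium chloride 7 (not isolated)
Conditions: i-PrMgCl·LiCl (1.1 equiv), THF, −20 °C, 2 h; then 6 (1.3 equiv), −20 → 0 °C; cold 1 M HCl
Reagents that add atoms: none
Why: Knochel Br/Mg exchange (helped by the ortho-OMe) tolerates the di-ortho-substituted ester at ≤0 °C, and the Weinreb ketone synthesis stops at the ketone because the magnesium chelate only collapses on work-up; no stereocentre is formed.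

**Step 5**
Reactants: 9 2-hydroxy-3-methoxy-5-methylbenzaldehyde
Product: 10 2,3-dihydroxy-5-methylbenzaldehyde
Conditions: BBr3 (2.5 equiv), CH2Cl2, −78 °C → rt; H2O
Reagents that add atoms: none
Why: BBr3 Lewis-acid cleavage of the aryl methyl ether frees the catechol and leaves the aldehyde intact.

**Step 6**
Reactants: 10 2,3-dihydroxy-5-methylbenzaldehyde
Product: 12 3-(allyloxy)-2-hydroxy-5-methylbenzaldehyde, via disodium catecholate 11 (not isolated)
Conditions: NaH (2.2 equiv), DMSO, 20 °C, 1 h; allyl bromide (1.0 equiv), 20 °C; 1 M HCl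
Reagents that add atoms: allyl bromide, C=CCBr
Why: Regioselective Williamson mono-alkylation of the dianion: the 2-phenoxide is conjugated to and chelated by the ortho-formyl group and is poorly nucleophilic, so one equivalent of allyl bromide reacts at the 3-phenoxide.

**Step 7**
Reactants: 8 allyl 6-fluoro-2-methoxy-3-(3-methylbutanoyl)benzoate; 12 3-(allyloxy)-2-hydroxy-5-methylbenzaldehyde
Product: 13 allyl 6-[2-(allyloxy)-6-formyl-4-methylphenoxy]-2-methoxy-3-(3-methylbutanoyl)benzoate
Conditions: 12 (1.1 equiv), K2CO3 (2.0 equiv), DMF, 70 °C, 12 h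
Reagents that add atoms: none
Why: SNAr: the fluoride is para to the ketone and ortho to the ester, so the Meisenheimer adduct is doubly stabilised; ring B is carried as the aldehyde so no free benzylic hydroxyl is present to trigger a Smiles rearrangement.

**Step 8**
Reactants: 13 allyl 6-[2-(allyloxy)-6-formyl-4-methylphenoxy]-2-methoxy-3-(3-methylbutanoyl)benzoate
Product: 14 allyl 6-[2-(allyloxy)-6-(hydroxymethyl)-4-methylphenoxy]-2-methoxy-3-(3-methylbutanoyl)benzoate
Conditions: NaBH4 (0.35 equiv), EtOH/CH2Cl2 (3:7), −78 °C; aq. NH4Cl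
Reagents that add atoms: none
Why: Chemoselective borohydride reduction: at −78 °C the aryl aldehyde is reduced far faster than the ortho-substituted aryl isobutyl ketone or the hindered ester, and any over-reduced diol is removed by chromatography.

**Step 9**
Reactants: 14 allyl 6-[2-(allyloxy)-6-(hydroxymethyl)-4-methylphenoxy]-2-methoxy-3-(3-methylbutanoyl)benzoate
Product: 15 allyl 6-[2-(allyloxy)-6-(hydroxymethyl)-4-methylphenoxy]-3-[(1S)-1-hydroxy-3-methylbutyl]-2-methoxybenzoate
Conditions: ketoreductase (engineered (S)-selective KRED), NADP+ (cat.), i-PrOH (15 vol %), DMSO (10 vol %), 0.1 M K-phosphate pH 7.0, 30 °C, 24 h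
Reagents that add atoms: none
Why: Enzymatic asymmetric ketone reduction: the ketoreductase (an NADPH-dependent alcohol dehydrogenase) delivers hydride to the re face of the aryl ketone (Prelog selectivity), which gives the (S)-carbinol, while isopropanol recycles the cofactor at neutral pH where both allyl groups survive.

**Step 10**
Reactants: 15 allyl 6-[2-(allyloxy)-6-(hydroxymethyl)-4-methylphenoxy]-3-[(1S)-1-hydroxy-3-methylbutyl]-2-methoxybenzoate
Product: 16 6-[2-hydroxy-6-(hydroxymethyl)-4-methylphenoxy]-3-[(1S)-1-hydroxy-3-methylbutyl]-2-methoxybenzoic acid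
Conditions: Pd(PPh3)4 (5 mol %), morpholine (10 equiv), THF, rt, 2 h; pH 4 citrate buffer work-up
Reagents that add atoms: none
Why: Tsuji–Trost deallylation: Pd(0) ionises both the allyl ester and the allyl aryl ether to π-allyl-Pd, which morpholine traps irreversibly, and the neutral conditions leave the benzylic (S)-carbinol untouched.

**Compound list**
1 | 1-bromo-4-fluoro-2-methoxybenzene | COc1cc(F)ccc1Br | starting material
2 | (3-bromo-6-fluoro-2-methoxyphenyl)lithium | COc1c([Li])c(F)ccc1Br | intermediate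
3 | 3-bromo-6-fluoro-2-methoxybenzoic acid | COc1c(C(=O)O)c(F)ccc1Br | intermediate
4 | allyl 3-bromo-6-fluoro-2-methoxybenzoate | COc1c(C(=O)OCC=C)c(F)ccc1Br | intermediate
5 | 3-methylbutanoyl chloride | CC(C)CC(=O)Cl | starting material
6 | N-methoxy-N,3-dimethylbutanamide | CON(C)C(=O)CC(C)C | intermediate
7 | [3-(allyloxycarbonyl)-4-fluoro-2-methoxyphenyl]magnesium chloride (LiCl complex) | COc1c(C(=O)OCC=C)c(F)ccc1[Mg]Cl | intermediate
8 | allyl 6-fluoro-2-methoxy-3-(3-methylbutanoyl)benzoate | COc1c(C(=O)OCC=C)c(F)ccc1C(=O)CC(C)C | intermediate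
9 | 2-hydroxy-3-methoxy-5-methylbenzaldehyde | COc1cc(C)cc(C=O)c1O | starting material
10 | 2,3-dihydroxy-5-methylbenzaldehyde | Cc1cc(O)c(O)c(C=O)c1 | intermediate
11 | disodium 3-formyl-5-methylbenzene-1,2-diolate | Cc1cc([O-])c([O-])c(C=O)c1.[Na+].[Na+] | intermediate
12 | 3-(allyloxy)-2-hydroxy-5-methylbenzaldehyde | C=CCOc1cc(C)cc(C=O)c1O | intermediate
13 | allyl 6-[2-(allyloxy)-6-formyl-4-methylphenoxy]-2-methoxy-3-(3-methylbutanoyl)benzoate | COc1c(C(=O)CC(C)C)ccc(Oc2c(OCC=C)cc(C)cc2C=O)c1C(=O)OCC=C | intermediate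
14 | allyl 6-[2-(allyloxy)-6-(hydroxymethyl)-4-methylphenoxy]-2-methoxy-3-(3-methylbutanoyl)benzoate | COc1c(C(=O)CC(C)C)ccc(Oc2c(OCC=C)cc(C)cc2CO)c1C(=O)OCC=C | intermediate
15 | allyl 6-[2-(allyloxy)-6-(hydroxymethyl)-4-methylphenoxy]-3-[(1S)-1-hydroxy-3-methylbutyl]-2-methoxybenzoate | COc1c([C@@H](O)CC(C)C)ccc(Oc2c(OCC=C)cc(C)cc2CO)c1C(=O)OCC=C | intermediate
16 | 6-[2-hydroxy-6-(hydroxymethyl)-4-methylphenoxy]-3-[(1S)-1-hydroxy-3-methylbutyl]-2-methoxybenzoic acid | COc1c([C@@H](O)CC(C)C)ccc(Oc2c(O)cc(C)cc2CO)c1C(=O)O | target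

**Totals**
Total step count: 10.
Longest linear sequence: 7 steps (1 → 2 → 4 → 7 → 8 → 9 → 10).

**Three steps most likely to fail, with fallbacks**

Step 9 (the ketoreductase may give low conversion or ee on the bulky diaryl ether ketone 14). The fallback sets out from 8 and moves the same enzymatic reduction to this much smaller ketone, before the ether union. KRED/NADP+/i-PrOH in pH 7 buffer gives allyl 6-fluoro-3-[(1S)-1-hydroxy-3-methylbutyl]-2-methoxybenzoate F1. Silylation (TBSOTf, 2,6-lutidine, CH2Cl2, 0 °C) gives allyl 3-[(1S)-1-(tert-butyldimethylsilyloxy)-3-methylbutyl]-6-fluoro-2-methoxybenzoate F2. SNAr with 12, now activated only by the ortho ester and therefore run harder (Cs2CO3, DMSO, 110 °C), gives allyl 6-[2-(allyloxy)-6-formyl-4-methylphenoxy]-3-[(1S)-1-(tert-butyldimethylsilyloxy)-3-methylbutyl]-2-methoxybenzoate F3. NaBH4 in MeOH at 0 °C gives allyl 6-[2-(allyloxy)-6-(hydroxymethyl)-4-methylphenoxy]-3-[(1S)-1-(tert-butyldimethylsilyloxy)-3-methylbutyl]-2-methoxybenzoate F4. TBAF buffered with AcOH in THF removes the silyl ether, and the route is rejoined at 15.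

Step 6 (the dianion mono-allylation may give the 2-O-allyl isomer or bis-allylation). The fallback sets out from 9, whose only free phenol is the one that must end up free, and blocks it before the second phenol is unmasked. TsCl/Et3N/DMAP in CH2Cl2 gives 2-formyl-6-methoxy-4-methylphenyl 4-methylbenzenesulfonate F5. BBr3 (CH2Cl2, −78 → 0 °C; sulfonates survive) gives 2-formyl-6-hydroxy-4-methylphenyl 4-methylbenzenesulfonate F6. Allyl bromide/K2CO3 in acetone at rt gives 2-(allyloxy)-6-formyl-4-methylphenyl 4-methylbenzenesulfonate F7. KOH in MeOH/H2O at 50 °C cleaves the activated aryl sulfonate, and the route is rejoined at 12 with unambiguous regiochemistry.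

Step 4 (the arylmagnesium may attack the allyl ester or add sluggishly to the Weinreb amide). The fallback sets out from 3 and uses the carboxylate itself as the protecting group, so no ester is present during the organometallic step. MeMgCl (1.0 equiv, THF, −20 °C) forms the magnesium carboxylate, i-PrMgCl·LiCl (1.2 equiv) performs the Br/Mg exchange, and addition of 6 followed by acidic work-up gives 6-fluoro-2-methoxy-3-(3-methylbutanoyl)benzoic acid F8. Allyl bromide/K2CO3 in DMF then gives the ester, and the route is rejoined at 8.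

**Further compounds**
F1 | step 9 | allyl 6-fluoro-3-[(1S)-1-hydroxy-3-methylbutyl]-2-methoxybenzoate | COc1c([C@@H](O)CC(C)C)ccc(F)c1C(=O)OCC=C
F2 | step 9 | allyl 3-[(1S)-1-(tert-butyldimethylsilyloxy)-3-methylbutyl]-6-fluoro-2-methoxybenzoate | COc1c([C@@H](O[Si](C)(C)C(C)(C)C)CC(C)C)ccc(F)c1C(=O)OCC=C
F3 | step 9 | allyl 6-[2-(allyloxy)-6-formyl-4-methylphenoxy]-3-[(1S)-1-(tert-butyldimethylsilyloxy)-3-methylbutyl]-2-methoxybenzoate | COc1c([C@@H](O[Si](C)(C)C(C)(C)C)CC(C)C)ccc(Oc2c(OCC=C)cc(C)cc2C=O)c1C(=O)OCC=C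
F4 | step 9 | allyl 6-[2-(allyloxy)-6-(hydroxymethyl)-4-methylphenoxy]-3-[(1S)-1-(tert-butyldimethylsilyloxy)-3-methylbutyl]-2-methoxybenzoate | COc1c([C@@H](O[Si](C)(C)C(C)(C)C)CC(C)C)ccc(Oc2c(OCC=C)cc(C)cc2CO)c1C(=O)OCC=C
F5 | step 6 | 2-formyl-6-methoxy-4-methylphenyl 4-methylbenzenesulfonate | COc1cc(C)cc(C=O)c1OS(=O)(=O)c1ccc(C)cc1
F6 | step 6 | 2-formyl-6-hydroxy-4-methylphenyl 4-methylbenzenesulfonate | Cc1ccc(cc1)S(=O)(=O)Oc1c(O)cc(C)cc1C=O
F7 | step 6 | 2-(allyloxy)-6-formyl-4-methylphenyl 4-methylbenzenesulfonate | C=CCOc1cc(C)cc(C=O)c1OS(=O)(=O)c1ccc(C)cc1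
F8 | step 4 | 6-fluoro-2-methoxy-3-(3-methylbutanoyl)benzoic acid | COc1c(C(=O)O)c(F)ccc1C(=O)CC(C)C
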